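Ring B is opened at C6=C7 (drimane numbering; C11 is the CH2OAr carbon on C9, C12 the exocyclic CH2 on C8). The C6=C7–C8(=C12) diene is read as a methylenated cyclohexenone, so the step on which everything rests is an intramolecular aldol condensation: a ring-A keto-aldehyde carrying the C6 aldehyde on C5 and an acetonyl group (C9–C8(=O)–C7H3) on quaternary C10 closes ring B and creates C6=C7 in one operation. The C8 carbonyl thus unveiled then directs the late union with umbelliferone (oxa-Michael at C11, C9 set by enolate protonation) and finally becomes C12. C10 comes from a palladium-catalysed decarboxylative allylation, C5 from hydroboration.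

Key step: step 9

Assumption: (S)-3-hydroxy-2,2-dimethylcyclohexan-1-one (1) is taken as a purchasable building block; otherwise it is one yeast reduction away from 2,2-dimethylcyclohexane-1,3-dione. Drimane numbering (C1–C12) is used for the atoms throughout.

**Route**

Step 1
Reactants: 1 (S)-3-hydroxy-2,2-dimethylcyclohexan-1-one
Product: 2 (S)-3-[(tert-butyldimethylsilyl)oxy]-2,2-dimethylcyclohexan-1-one
Conditions: TBSCl, imidazole, DMF, 40 °C
Reagents that add atoms: tert-butyldimethylsilyl chloride, CC(C)(C)[Si](C)(C)Cl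
Why: Silyl ether protection of the C3 hydroxyl, which must survive the enolate, borane and organometallic steps; the C3 stereocentre is not touched.

Step 2
Reactants: 2 (S)-3-[(tert-butyldimethylsilyl)oxy]-2,2-dimethylcyclohexan-1-one
Product: 3 (3S,6RS)-3-[(tert-butyldimethylsilyl)oxy]-2,2,6-trimethylcyclohexan-1-one
Conditions: LDA, THF, −78 °C; MeI, −78 → 0 °C
Reagents that add atoms: iodomethane, CI
Why: Enolate alkylation at the only enolisable α-carbon (the other is quaternary) installs the future C10 methyl; the new centre forms as an epimer mixture that does not matter because it is planarised in step 3.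

Step 3
Reactants: 3 (3S,6RS)-3-[(tert-butyldimethylsilyl)oxy]-2,2,6-trimethylcyclohexan-1-one
Product: 4 allyl (5S)-5-[(tert-butyldimethylsilyl)oxy]-2,6,6-trimethylcyclohex-1-en-1-yl carbonate
Conditions: KHMDS, THF, −78 → 0 °C; allyl chloroformate, −78 °C → rt
Reagents that add atoms: allyl chloroformate, C=CCOC(=O)Cl
Why: O-Acylation of the single possible, tetrasubstituted enolate gives the allyl enol carbonate needed for the decarboxylative Tsuji allylation; any C-acylated allyl β-keto ester would converge on the same product in step 4.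

Step 4
Reactants: 4 allyl (5S)-5-[(tert-butyldimethylsilyl)oxy]-2,6,6-trimethylcyclohex-1-en-1-yl carbonate
Product: 5 (3S,6R)-6-allyl-3-[(tert-butyldimethylsilyl)oxy]-2,2,6-trimethylcyclohexan-1-one
Conditions: Pd2(dba)3 (2.5 mol %), (R)-t-BuPHOX (6 mol %), THF, 25 °C
Reagents that add atoms: none
Why: Decarboxylative asymmetric allylic alkylation (Tsuji allylation): zerovalent palladium ionises the carbonate, CO2 is lost and the allyl group is returned to C10 of the enolate under ligand control, which should override the weak bias of the remote C3 silyloxy group; the R-ligand is chosen on the assumption that the S-ligand/S-ketone correlation of the parent 2-allyl-2-methylcyclohexanone series holds here.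

Step 5
Reactants: 5 (3S,6R)-6-allyl-3-[(tert-butyldimethylsilyl)oxy]-2,2,6-trimethylcyclohexan-1-one
Product: 6 tert-butyldimethyl{[(1S,4R)-4-allyl-2,2,4-trimethyl-3-methylidenecyclohexyl]oxy}silane
Conditions: Cp2Ti(CH2)(Cl)AlMe2 (Tebbe reagent), pyridine (cat.), THF–toluene, −40 °C → rt
Reagents that add atoms: Tebbe reagent, C[Al-]1(C)C[Ti]([Cl+]1)(C1C=CC=C1)C1C=CC=C1
Why: Titanium-methylidene (Tebbe) carbonyl olefination is chosen because the ketone, flanked by two quaternary carbons, is non-enolisable and too hindered for a phosphorus ylide; it introduces C6 as an exocyclic methylene that has no allylic hydrogen and so cannot migrate.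

Step 6
Reactants: 6 tert-butyldimethyl{[(1S,4R)-4-allyl-2,2,4-trimethyl-3-methylidenecyclohexyl]oxy}silane
Product: 7 1-[(1R,4S)-4-[(tert-butyldimethylsilyl)oxy]-1,3,3-trimethyl-2-methylidenecyclohexyl]propan-2-one
Conditions: PdCl2 (10 mol %), CuCl, O2 (1 atm), DMF–H2O 7:1, rt
Reagents that add atoms: water, O
Why: Wacker–Tsuji oxidation is selective for the monosubstituted allyl terminus and gives the Markovnikov methyl ketone (C8=O, C7H3), while the hindered 1,1-disubstituted exocyclic alkene stays inert.

Step 7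
Reactants: 7 1-[(1R,4S)-4-[(tert-butyldimethylsilyl)oxy]-1,3,3-trimethyl-2-methylidenecyclohexyl]propan-2-one
Product: 9 1-[(1R,2R,4S)-4-[(tert-butyldimethylsilyl)oxy]-2-(hydroxymethyl)-1,3,3-trimethylcyclohexyl]propan-2-ol, via bis(borane) adduct 8 (not isolated)
Conditions: BH3·THF (3 equiv), THF, 0 °C → rt; then NaOH, H2O2, 0 °C → rt
Reagents that add atoms: hydrogen peroxide, OO
Why: Hydroboration–oxidation places boron on the exocyclic carbon and delivers H to C5 from the α-face, opposite the axial methyl groups on C4 and C10 in the chair with equatorial OTBS, so that H-5 is trans to the C10 methyl and the CH2OH group is equatorial; the ketone is reduced in passing to carbinol epimers that are re-oxidised in step 8.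

Step 8
Reactants: 9 1-[(1R,2R,4S)-4-[(tert-butyldimethylsilyl)oxy]-2-(hydroxymethyl)-1,3,3-trimethylcyclohexyl]propan-2-ol
Product: 10 (1R,3S,6R)-3-[(tert-butyldimethylsilyl)oxy]-2,2,6-trimethyl-6-(2-oxopropyl)cyclohexane-1-carbaldehyde
Conditions: Dess–Martin periodinane (2.6 equiv), NaHCO3, CH2Cl2, 0 °C → rt
Reagents that add atoms: none
Why: Dess–Martin oxidation converts both alcohols (primary to the C6 aldehyde, secondary to the C8 ketone) under near-neutral conditions that should not epimerise C5.

Step 9
Reactants: 10 (1R,3S,6R)-3-[(tert-butyldimethylsilyl)oxy]-2,2,6-trimethyl-6-(2-oxopropyl)cyclohexane-1-carbaldehyde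
Product: 12 (4aR,6S,8aR)-6-[(tert-butyldimethylsilyl)oxy]-5,5,8a-trimethyl-4a,5,6,7,8,8a-hexahydronaphthalen-2(1H)-one, via aldol adduct 11 (not isolated)
Conditions: NaOMe (0.3 equiv), MeOH, 0 → 50 °C
Reagents that add atoms: none
Why: Methoxide reversibly forms the methyl-ketone enolate at C7, which attacks the C6 aldehyde to give β-hydroxy ketone 11, and E1cB loss of water then delivers the conjugated enone, so that C6=C7 is made as σ- and π-bond in one flask; this is an intramolecular aldol condensation, the closing event of a Robinson annulation being its closest relative. Ring B closes in the 6-(enolexo)-exo-trig mode, the only productive one, because the other enolates (C9 of the ketone, C5 of the aldehyde) could only give four-membered aldols, which revert. No stereocentre is created: the carbinol centre of 11 is lost on dehydration, and C5, whose α-proton is shielded by the two flanking quaternary carbons, should keep the configuration from step 7, the trans-fused octalone being in any case the expected thermodynamic epimer. The selectivity needed is therefore purely regiochemical (C7 versus C9 enolate, dehydration into conjugation) and is secured by ring size and conjugation; the silyl ether, the quaternary C10 and the C3 centre are inert to catalytic methoxide.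

Step 10
Reactants: 12 (4aR,6S,8aR)-6-[(tert-butyldimethylsilyl)oxy]-5,5,8a-trimethyl-4a,5,6,7,8,8a-hexahydronaphthalen-2(1H)-one
Product: 15 (4aR,6S,8aS)-6-[(tert-butyldimethylsilyl)oxy]-5,5,8a-trimethyl-1-methylidene-4a,5,6,7,8,8a-hexahydronaphthalen-2(1H)-one, via Mannich base 13 (not isolated), via methiodide salt 14 (not isolated)
Conditions: LDA, THF, −78 °C; CH2=NMe2+ I− (Eschenmoser's salt), −78 °C → rt; then MeI, CH2Cl2, rt; then aq. NaHCO3, rt; product used crude
Reagents that add atoms: N,N-dimethylmethyleneiminium iodide (Eschenmoser's salt), C=[N+](C)C.[I-]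
Why: Kinetic α'-deprotonation of the enone at C9, Mannich reaction with Eschenmoser's salt, quaternisation and E1cB loss of trimethylamine (the classical α-methylenation sequence) install C11 as an exocyclic methylene; the C9 centre of 13 is destroyed, so its configuration is irrelevant.

Step 11
Reactants: 15 (4aR,6S,8aS)-6-[(tert-butyldimethylsilyl)oxy]-5,5,8a-trimethyl-1-methylidene-4a,5,6,7,8,8a-hexahydronaphthalen-2(1H)-one; 16 umbelliferone (7-hydroxy-2H-chromen-2-one)
Product: 17 7-{[(1S,4aR,6S,8aS)-6-[(tert-butyldimethylsilyl)oxy]-5,5,8a-trimethyl-2-oxo-1,2,4a,5,6,7,8,8a-octahydronaphthalen-1-yl]methoxy}-2H-chromen-2-one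
Conditions: 16 (1.5 equiv), Cs2CO3 (10 mol %), MeCN, 0 °C → rt; AcOH quench
Reagents that add atoms: none
Why: Oxa-Michael addition of the phenoxide to the unhindered exocyclic C11 of the cross-conjugated dienone gives a C8 enolate that should be protonated on the α-face, anti to the axial C10 methyl, placing H-9 α and the aryloxymethyl group equatorial (9β), which is also the epimer expected on equilibration.

Step 12
Reactants: 17 7-{[(1S,4aR,6S,8aS)-6-[(tert-butyldimethylsilyl)oxy]-5,5,8a-trimethyl-2-oxo-1,2,4a,5,6,7,8,8a-octahydronaphthalen-1-yl]methoxy}-2H-chromen-2-one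
Product: 18 7-{[(1S,4aR,6S,8aS)-6-[(tert-butyldimethylsilyl)oxy]-5,5,8a-trimethyl-2-methylidene-1,2,4a,5,6,7,8,8a-octahydronaphthalen-1-yl]methoxy}-2H-chromen-2-one
Conditions: Zn, CH2Br2, TiCl4, THF–CH2Cl2, 0 °C → rt
Reagents that add atoms: dibromomethane, BrCBr
Why: Takai–Lombardo methylenation, a non-basic and ketone-selective gem-dimetallic olefination, converts the C8 carbonyl into the C12 methylene without enolising C9 (which would epimerise it or expel the β-aryloxide) and should leave the coumarin lactone untouched.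

Step 13
Reactants: 18 7-{[(1S,4aR,6S,8aS)-6-[(tert-butyldimethylsilyl)oxy]-5,5,8a-trimethyl-2-methylidene-1,2,4a,5,6,7,8,8a-octahydronaphthalen-1-yl]methoxy}-2H-chromen-2-one
Product: 19 7-{[(1S,4aR,6S,8aS)-6-hydroxy-5,5,8a-trimethyl-2-methylidene-1,2,4a,5,6,7,8,8a-octahydronaphthalen-1-yl]methoxy}-2H-chromen-2-one (target)
Conditions: HF·pyridine, THF, 0 °C → rt
Reagents that add atoms: none
Why: Fluoride-mediated desilylation of the hindered secondary silyl ether under mildly acidic conditions that the diene, the aryl ether and the lactone should tolerate; no stereocentre is affected.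

**Compound list**

1 | (S)-3-hydroxy-2,2-dimethylcyclohexan-1-one | O=C1C(C)(C)[C@@H](O)CCC1 | starting material
2 | (S)-3-[(tert-butyldimethylsilyl)oxy]-2,2-dimethylcyclohexan-1-one | O=C1C(C)(C)[C@@H](O[Si](C)(C)C(C)(C)C)CCC1 | intermediate
3 | (3S,6RS)-3-[(tert-butyldimethylsilyl)oxy]-2,2,6-trimethylcyclohexan-1-one | O=C1C(C)(C)[C@@H](O[Si](C)(C)C(C)(C)C)CCC1C | intermediate
4 | allyl (5S)-5-[(tert-butyldimethylsilyl)oxy]-2,6,6-trimethylcyclohex-1-en-1-yl carbonate | C=CCOC(=O)OC1=C(C)CC[C@H](O[Si](C)(C)C(C)(C)C)C1(C)C | intermediate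
5 | (3S,6R)-6-allyl-3-[(tert-butyldimethylsilyl)oxy]-2,2,6-trimethylcyclohexan-1-one | O=C1C(C)(C)[C@@H](O[Si](C)(C)C(C)(C)C)CC[C@]1(C)CC=C | intermediate
6 | tert-butyldimethyl{[(1S,4R)-4-allyl-2,2,4-trimethyl-3-methylidenecyclohexyl]oxy}silane | C=C1C(C)(C)[C@@H](O[Si](C)(C)C(C)(C)C)CC[C@]1(C)CC=C | intermediate
7 | 1-[(1R,4S)-4-[(tert-butyldimethylsilyl)oxy]-1,3,3-trimethyl-2-methylidenecyclohexyl]propan-2-one | C=C1C(C)(C)[C@@H](O[Si](C)(C)C(C)(C)C)CC[C@]1(C)CC(C)=O | intermediate
8 | bis(borane) adduct of 7 (C6–BH2 alkylborane and C8–O–BH2 alkoxyborane; formal monomeric composition; not isolated) | [BH2]C[C@H]1C(C)(C)[C@@H](O[Si](C)(C)C(C)(C)C)CC[C@]1(C)CC(C)O[BH2] | intermediate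
9 | 1-[(1R,2R,4S)-4-[(tert-butyldimethylsilyl)oxy]-2-(hydroxymethyl)-1,3,3-trimethylcyclohexyl]propan-2-ol (carbinol epimers) | OC[C@H]1C(C)(C)[C@@H](O[Si](C)(C)C(C)(C)C)CC[C@]1(C)CC(C)O | intermediate
10 | (1R,3S,6R)-3-[(tert-butyldimethylsilyl)oxy]-2,2,6-trimethyl-6-(2-oxopropyl)cyclohexane-1-carbaldehyde | O=C[C@H]1C(C)(C)[C@@H](O[Si](C)(C)C(C)(C)C)CC[C@]1(C)CC(C)=O | intermediate
11 | (4aR,6S,8aR)-6-[(tert-butyldimethylsilyl)oxy]-4-hydroxy-5,5,8a-trimethyloctahydronaphthalen-2(1H)-one (aldol adduct; C4 epimers; not isolated) | O=C1CC(O)[C@H]2C(C)(C)[C@@H](O[Si](C)(C)C(C)(C)C)CC[C@]2(C)C1 | intermediate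
12 | (4aR,6S,8aR)-6-[(tert-butyldimethylsilyl)oxy]-5,5,8a-trimethyl-4a,5,6,7,8,8a-hexahydronaphthalen-2(1H)-one | O=C1C=C[C@H]2C(C)(C)[C@@H](O[Si](C)(C)C(C)(C)C)CC[C@]2(C)C1 | intermediate
13 | 1-[(dimethylamino)methyl] derivative of 12 (Mannich base; C1 epimers; not isolated) | O=C1C=C[C@H]2C(C)(C)[C@@H](O[Si](C)(C)C(C)(C)C)CC[C@]2(C)C1CN(C)C | intermediate
14 | trimethylammonium iodide of 13 (methiodide salt; not isolated) | O=C1C=C[C@H]2C(C)(C)[C@@H](O[Si](C)(C)C(C)(C)C)CC[C@]2(C)C1C[N+](C)(C)C.[I-] | intermediate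
15 | (4aR,6S,8aS)-6-[(tert-butyldimethylsilyl)oxy]-5,5,8a-trimethyl-1-methylidene-4a,5,6,7,8,8a-hexahydronaphthalen-2(1H)-one | O=C1C=C[C@H]2C(C)(C)[C@@H](O[Si](C)(C)C(C)(C)C)CC[C@]2(C)C1=C | intermediate
16 | umbelliferone (7-hydroxy-2H-chromen-2-one) | Oc1ccc2ccc(=O)oc2c1 | starting material
17 | 7-{[(1S,4aR,6S,8aS)-6-[(tert-butyldimethylsilyl)oxy]-5,5,8a-trimethyl-2-oxo-1,2,4a,5,6,7,8,8a-octahydronaphthalen-1-yl]methoxy}-2H-chromen-2-one | O=C1C=C[C@H]2C(C)(C)[C@@H](O[Si](C)(C)C(C)(C)C)CC[C@]2(C)[C@H]1COc1ccc2ccc(=O)oc2c1 | intermediate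
18 | 7-{[(1S,4aR,6S,8aS)-6-[(tert-butyldimethylsilyl)oxy]-5,5,8a-trimethyl-2-methylidene-1,2,4a,5,6,7,8,8a-octahydronaphthalen-1-yl]methoxy}-2H-chromen-2-one | C=C1C=C[C@H]2C(C)(C)[C@@H](O[Si](C)(C)C(C)(C)C)CC[C@]2(C)[C@H]1COc1ccc2ccc(=O)oc2c1 | intermediate
19 | 7-{[(1S,4aR,6S,8aS)-6-hydroxy-5,5,8a-trimethyl-2-methylidene-1,2,4a,5,6,7,8,8a-octahydronaphthalen-1-yl]methoxy}-2H-chromen-2-one | C=C1C=C[C@H]2C(C)(C)[C@@H](O)CC[C@]2(C)[C@H]1COc1ccc2ccc(=O)oc2c1 | target

**Summary**

Total step count: 13. Longest linear sequence: 13 steps (from 1; umbelliferone 16 enters at step 11).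

Steps most likely to fail:

1. Step 11 (oxa-Michael union). The conjugate addition is reversible, so the aryloxide may be lost again on work-up or chromatography; the cross-conjugated dienone may oligomerise before it is trapped; and protonation of the enolate may not be fully α-face selective. Fallback, forming the C–O bond by Mitsunobu substitution instead of conjugate addition: setting out from enone 12, α'-hydroxymethylation (LDA, THF, −78 °C; monomeric CH2O; C9 epimers equilibrated with catalytic DBU toward the equatorial isomer) would give the 9β-hydroxymethyl enone F2. Takai–Lombardo methylenation would then give the homoallylic alcohol F3, and Mitsunobu etherification of F3 with umbelliferone 16 (PPh3, DIAD, THF) comes back to the route at 18.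

2. Step 12 (methylenation of the β-aryloxy enone). Lewis-acid or adventitious base may trigger β-elimination of the aryloxide or epimerisation at C9, and addition to the hindered carbonyl may be sluggish. Fallback, a Peterson olefination: setting out from 17, Me3SiCH2MgCl/CeCl3 (THF, −78 °C) should add 1,2 to give the β-hydroxysilane F4. HF·pyridine would then effect acid-type Peterson elimination and cleavage of the silyl ether in the same flask, coming back at the target 19.

3. Step 5 (olefination of the ketone between two quaternary carbons). Steric shielding may stop carbonyl addition, or the titanium reagent may be consumed at the allyl terminus. Fallback, addition then dehydration: setting out from 5, MeLi/CeCl3 (THF, −78 → 0 °C) should give the tertiary carbinol F1. Burgess reagent (benzene, 60 °C) would dehydrate it by syn-elimination, which can only go toward the new methyl group because both ring neighbours are quaternary; the sequence comes back at 6.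

Further compounds
F1 | step 5 | (3S,6R)-6-allyl-3-[(tert-butyldimethylsilyl)oxy]-1,2,2,6-tetramethylcyclohexan-1-ol (C1 epimers) | CC1(O)C(C)(C)[C@@H](O[Si](C)(C)C(C)(C)C)CC[C@]1(C)CC=C
F2 | step 11 | (1S,4aR,6S,8aS)-6-[(tert-butyldimethylsilyl)oxy]-1-(hydroxymethyl)-5,5,8a-trimethyl-4a,5,6,7,8,8a-hexahydronaphthalen-2(1H)-one | O=C1C=C[C@H]2C(C)(C)[C@@H](O[Si](C)(C)C(C)(C)C)CC[C@]2(C)[C@H]1CO
F3 | step 11 | [(1S,4aR,6S,8aS)-6-[(tert-butyldimethylsilyl)oxy]-5,5,8a-trimethyl-2-methylidene-1,2,4a,5,6,7,8,8a-octahydronaphthalen-1-yl]methanol | C=C1C=C[C@H]2C(C)(C)[C@@H](O[Si](C)(C)C(C)(C)C)CC[C@]2(C)[C@H]1CO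
F4 | step 12 | 7-{[(1S,4aR,6S,8aS)-6-[(tert-butyldimethylsilyl)oxy]-2-hydroxy-5,5,8a-trimethyl-2-[(trimethylsilyl)methyl]-1,2,4a,5,6,7,8,8a-octahydronaphthalen-1-yl]methoxy}-2H-chromen-2-one (C2 epimers) | C[Si](C)(C)CC1(O)C=C[C@H]2C(C)(C)[C@@H](O[Si](C)(C)C(C)(C)C)CC[C@]2(C)[C@H]1COc1ccc2ccc(=O)oc2c1
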